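(The data are calculated for substances that don't exist, and the scatter is random.)

The vessel is closed and stirred, its gas saturation concentration is held at 28 mM, and none of the gas is in solution at the start. The flask holds less enzyme than either run.

| flask | starting material | gas | enzyme | remark | time |
|---|---|---|---|---|---|
| elm | 0.082 M | 28 mM (held) | 11 µM | run made earlier |  |
| alder | 0.082 M | 28 mM (held) | 18 µM | run made earlier |  |
| flask | 0.082 M | 28 mM (held) | 8.2 µM |  | 2.0 h |

- elm (time / h: target / %): 0.133: 36; 0.333: 69; 0.667: 82; 1.00: 86; 1.33: 86; 2.00: 84; 2.50: 87
- alder (time / h: target / %): 0.133: 33; 0.333: 69; 0.667: 81; 1.00: 86; 1.33: 85; 2.00: 84; 2.50: 84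

(standard deviation of a reading: 2 percentage points)

- at the start none of the gas is in solution

- dawn: doubling the saturation concentration of gas, all else as stated
- dusk: doubling the transfer coefficient of the gas, all else as stated
- autumn: doubling the amount of enzyme, all else as stated

- how much target there is at 2.0 h, in percent of the starting material charged
- the change that raises the amount of target at 2.0 h, in percent of the starting material charged most ("none" if none brings more than 2 percentage points) (dawn / dusk / autumn / none)
- amount of target at 2.0 h, in percent of the starting material charged, after dusk

Late in each run I replace the curve by its mean. From 1.00 h on, elm averages 85.8% and alder 84.7%. Together they give a plateau reading of 85.2%, and the error of that mean is 0.71 percentage points.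

The first readings, 36% in elm and 33% in alder, do not rise, although alder holds more enzyme than elm, so I suspect gas transfer is the rate-limiting step in these runs. Their mean gives a first slope of 0.213 M h⁻¹.

I define the filling time as the plateau amount of target divided by the first slope:

filling time = 0.329 h

Two extreme versions bracket the flask.

Fast version: the first slope lasts, so [target] reaches the plateau at the filling time.

Slow version: the slope fades with the distance from the plateau, and the time stretches with falling enzyme to 0.441 h:

[target] = plateau × (one − exp(−t/0.441 h)) = 84.3% at 2.0 h

The elm reading of 69% at 0.333 h lies between the plateau and the 54.2% of the fading curve without stretching. So I expect 84.3% to 85.2% in the flask, give or take the error of the mean. If gas transfer sets the slope, dusk brings the filling time to 0.165 h, shorter than 2.0 h, so I keep the same plateau reading after dusk.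

The forecast says 85%, from 82% to 87%, a range wider than mine. It picks dawn and gives 85% after dusk: “Faster transfer (dusk) only arrives sooner”.

The flask gives 84.8%. Dawn adds 7 points, dusk 0 points and autumn 0 points. After dusk the flask holds 84.8%.

    gas ⇌ second substrate, rate k1*(csat - [second substrate]) (kL = 0.00270 s⁻¹)
    second substrate + starting complex ⇌ ternary complex (K = 64.0 L mol⁻¹, k = 24000 L mol⁻¹ s⁻¹)
    starting material + enzyme ⇌ starting complex (K = 37.0 L mol⁻¹, k = 1100 L mol⁻¹ s⁻¹)
    ternary complex ⇌ enzyme + target (K = 0.0840 M, k = 130 s⁻¹)

The flask at 2.0 h stands 6.08 filling times from its start, and at 20.0 h it still holds 84.8%. The neighbouring flask is the same charge read at 30 min, which is 1.52 filling times. There the fast version gives the plateau, and the slow version gives 57.8%. That neighbour gives 77.5% of target, with 23% of the starting material still there unbound.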